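Everything rests on cutting ring A at C8–C8a and C6–C7, which takes the flavone back to a 3-oxygenated cyclobutenone and an ynol silyl ether that already holds the whole C1''–C5'' chain and the (R)-centre C2'', both drawn from (R)-limonene. One thermal benzannulation makes those two bonds, re-forms C4a–C8a and delivers ring A with its three oxygens differentiated from the outset: O8a as the only free hydroxyl, beside the chain-bearing C8, and O5 and O7 as silyl ethers. Ortho-formylation at C4a, acetylide addition, oxidation and amine-mediated 6-endo closure through O8a then build ring C, and one fluoride treatment unmasks the three phenols.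

Key step: step 7

Remarks on the chemistry (assumptions)
- O5 is carried as a triisopropylsilyl ether (cyclobutenone 11), not as an alkyl ether. A 5-O-alkyl group peri to C4=O would need a boron or magnesium halide at the end, which can protonate the two 1,1-disubstituted alkenes and let O7 cyclise onto the isopropenyl group. With silicon on O5, O7 and O4', one buffered fluoride step finishes the synthesis.
- Atom bookkeeping: C1''–C5'' are C3, C4, C5, C6 and C1 of limonene. Limonene C2 (the ester carbon) becomes the oxygen-bearing ynolate carbon and ends as C7; C8 is the carbon of CH2Br2.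
- (+)-Limonene 1,2-oxide (the cis/trans mixture made from (R)-limonene), cyclobutane-1,3-dione and 4-ethynylphenol are taken as catalogue compounds. Both epoxide diastereomers converge in step 1.

Step 1
Reactants: 1 (+)-limonene 1,2-oxide, (4R)-1-methyl-4-(prop-1-en-2-yl)-7-oxabicyclo[4.1.0]heptane
Product: 3 (3R)-6-oxo-3-(prop-1-en-2-yl)heptanal, via limonene-1,2-diol 2 (not isolated)
Conditions: H5IO6 (1.2 equiv), THF/H2O, 0 °C → rt
Reagents that add atoms: water, O
Why: Acid-catalysed epoxide hydrolysis followed by periodate glycol cleavage should open either epoxide diastereomer to the same keto aldehyde; the only stereocentre of the target (C2'') is bought here as C4 of 1 and is not touched.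

Step 2
Reactants: 3 (3R)-6-oxo-3-(prop-1-en-2-yl)heptanal
Product: 4 (3R)-6-oxo-3-(prop-1-en-2-yl)heptanoic acid
Conditions: NaClO2, NaH2PO4, 2-methylbut-2-ene, t-BuOH/H2O, 0 °C → rt
Reagents that add atoms: sodium chlorite, [Na+].[O-]Cl=O
Why: Pinnick oxidation converts the aldol-prone aldehyde to the acid under buffered conditions in which the methyl ketone is inert and the sacrificial alkene traps hypochlorous acid before it can reach the isopropenyl group.

Step 3
Reactants: 4 (3R)-6-oxo-3-(prop-1-en-2-yl)heptanoic acid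
Product: 5 methyl (3R)-6-oxo-3-(prop-1-en-2-yl)heptanoate
Conditions: Me3SiCHN2, PhMe/MeOH, 0 °C → rt
Reagents that add atoms: (trimethylsilyl)diazomethane, C[Si](C)(C)C=[N+]=[N-]
Why: O-methylation of the carboxylic acid by the diazoalkane is a neutral esterification, so the acid-sensitive isopropenyl group and the enolisable ketone see neither acid nor base.

Step 4
Reactants: 5 methyl (3R)-6-oxo-3-(prop-1-en-2-yl)heptanoate
Product: 6 methyl (3R)-6-methyl-3-(prop-1-en-2-yl)hept-6-enoate
Conditions: Ph3PCH3Br, KN(SiMe3)2, THF, 0 °C; then 5, −78 °C → rt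
Reagents that add atoms: methyltriphenylphosphonium bromide, C[P+](c1ccccc1)(c1ccccc1)c1ccccc1.[Br-]
Why: Wittig methylenation with the preformed non-stabilised ylide is selective for the ketone over the ester and installs C5''=CH2; the stereocentre is β to both carbonyl groups and cannot epimerise.

Step 5
Reactants: 6 methyl (3R)-6-methyl-3-(prop-1-en-2-yl)hept-6-enoate
Product: 9 triisopropyl{[(4R)-7-methyl-4-(prop-1-en-2-yl)oct-7-en-1-yn-1-yl]oxy}silane, via lithium dibromoenolate 7 (not isolated), via lithium ynolate 8 (not isolated)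
Conditions: CH2Br2, LiTMP (lithium 2,2,6,6-tetramethylpiperidide), THF, −78 °C; LiN(SiMe3)2, −78 → −20 °C; n-BuLi, −78 °C → rt; i-Pr3SiCl, −78 °C → rt
Reagents that add atoms: dibromomethane, BrCBr; chlorotriisopropylsilane, CC(C)[Si](Cl)(C(C)C)C(C)C
Why: Kowalski homologation, in which LiCHBr2 adds to the ester, the derived enolate 7 undergoes bromine–lithium exchange and a carbenoid 1,2-shift of the alkyl group to give ynolate 8, and the bulky silyl chloride traps 8 on oxygen, not on carbon.

Step 6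
Reactants: 10 cyclobutane-1,3-dione
Product: 11 3-[(triisopropylsilyl)oxy]cyclobut-2-en-1-one
Conditions: i-Pr3SiOTf, Et3N, CH2Cl2, −78 → 0 °C; non-aqueous work-up
Reagents that add atoms: triisopropylsilyl trifluoromethanesulfonate, CC(C)[Si](OS(=O)(=O)C(F)(F)F)(C(C)C)C(C)C
Why: O-silylation of the enolate of a strongly acidic cyclic 1,3-dione should give the vinylogous silyl ester, the silicon counterpart of a 3-alkoxycyclobutenone.

Step 7
Reactants: 9 triisopropyl{[(4R)-7-methyl-4-(prop-1-en-2-yl)oct-7-en-1-yn-1-yl]oxy}silane, 11 3-[(triisopropylsilyl)oxy]cyclobut-2-en-1-one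
Product: 16 2-[(2R)-5-methyl-2-(prop-1-en-2-yl)hex-5-en-1-yl]-3,5-bis[(triisopropylsilyl)oxy]phenol, via vinylketene 12 (not isolated), via vinylcyclobutenone 13 (not isolated), via dienylketene 14 (not isolated), via cyclohexadienone 15 (not isolated)
Conditions: 9 (1.0 equiv), 11 (1.3 equiv, added in portions), degassed PhMe (0.5 M), sealed tube, 80 → 110 °C
Reagents that add atoms: none
Why: Danheiser benzannulation, a cascade of four pericyclic events: thermal 4π-opening of 11 across C4a–C8a gives vinylketene 12, whose ketene C=C adds [2+2] to the ynol ether so that the nucleophilic alkyne carbon (future C8) bonds to the ketene carbonyl carbon (C8a) and the oxygen-bearing carbon (C7) bonds to the ketene α-carbon (C6), giving 13. 4π-Opening of 13 across C6–C8a then gives dienylketene 14, which closes ring A by a thermal disrotatory 6π-electrocyclisation that re-forms C4a–C8a (cyclohexadienone 15) and enolises to phenol 16. The closest known reaction type is the thermal aromatic annulation of cyclobutenones with trialkylsiloxyalkynes; a 3-siloxy donor on the four-membered ring is an uncommon but mechanistically ordinary variation. No lasting stereocentre is made (the sp3 ring carbon of 13 is lost on opening), and C2'', separated from the alkyne by C1''H2 and not enolisable, is carried through unchanged. The step needs regiocontrol of the ketene–alkyne union and chemoselectivity over the two 1,1-disubstituted alkenes: the polarisation of the ynol ether secures the first and so places the chain between the one free hydroxyl (O8a) and the O7 silyl ether, and the far greater ketenophilicity of the electron-rich alkyne secures the second.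

Step 8
Reactants: 16 2-[(2R)-5-methyl-2-(prop-1-en-2-yl)hex-5-en-1-yl]-3,5-bis[(triisopropylsilyl)oxy]phenol
Product: 18 2-hydroxy-3-[(2R)-5-methyl-2-(prop-1-en-2-yl)hex-5-en-1-yl]-4,6-bis[(triisopropylsilyl)oxy]benzaldehyde, via salicyl alcohol 17 (not isolated)
Conditions: MgCl2, Et3N, (CH2O)n, THF, reflux
Reagents that add atoms: paraformaldehyde (as formaldehyde), C=O
Why: Casnati–Skattebøl ortho-formylation, in which magnesium bound to the phenol oxygen delivers formaldehyde to the only free ortho carbon (C4a) and the resulting salicyl alkoxide 17 is oxidised by hydride transfer to a second formaldehyde, so C6 (para to the hydroxyl) is not attacked.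

Step 9
Reactants: 19 4-ethynylphenol
Product: 20 (4-ethynylphenoxy)triisopropylsilane
Conditions: i-Pr3SiCl, imidazole, DMF, 0 °C → rt
Reagents that add atoms: chlorotriisopropylsilane, CC(C)[Si](Cl)(C(C)C)C(C)C
Why: Imidazole-mediated silylation masks the acidic 4'-hydroxyl so that a soluble monolithium acetylide can be made, and it puts the same fluoride-labile group on all three phenol oxygens.

Step 10
Reactants: 18 2-hydroxy-3-[(2R)-5-methyl-2-(prop-1-en-2-yl)hex-5-en-1-yl]-4,6-bis[(triisopropylsilyl)oxy]benzaldehyde, 20 (4-ethynylphenoxy)triisopropylsilane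
Product: 22 2-(1-hydroxy-3-{4-[(triisopropylsilyl)oxy]phenyl}prop-2-yn-1-yl)-6-[(2R)-5-methyl-2-(prop-1-en-2-yl)hex-5-en-1-yl]-3,5-bis[(triisopropylsilyl)oxy]phenol (both carbinol epimers), via lithium acetylide 21 (not isolated)
Conditions: 20 (2.5 equiv), n-BuLi (2.4 equiv), THF, −78 °C; then 18, −78 → −40 °C; aq. NH4Cl at −78 °C
Reagents that add atoms: none
Why: 1,2-Addition of a lithium acetylide to the aldehyde (the first equivalent only deprotonates the phenol) forms the C3–C4 bond; the new carbinol centre at C4 is formed without control and is erased in step 11, and the cold quench forestalls silyl transfer from O5 to the alkoxide.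

Step 11
Reactants: 22 2-(1-hydroxy-3-{4-[(triisopropylsilyl)oxy]phenyl}prop-2-yn-1-yl)-6-[(2R)-5-methyl-2-(prop-1-en-2-yl)hex-5-en-1-yl]-3,5-bis[(triisopropylsilyl)oxy]phenol
Product: 23 1-{2-hydroxy-3-[(2R)-5-methyl-2-(prop-1-en-2-yl)hex-5-en-1-yl]-4,6-bis[(triisopropylsilyl)oxy]phenyl}-3-{4-[(triisopropylsilyl)oxy]phenyl}prop-2-yn-1-one
Conditions: activated MnO2 (excess), CH2Cl2, rt
Reagents that add atoms: none
Why: MnO2 oxidation is selective for the doubly activated (benzylic and propargylic) alcohol and should leave the isolated alkenes, the silyl ethers and the phenol alone.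

Step 12
Reactants: 23 1-{2-hydroxy-3-[(2R)-5-methyl-2-(prop-1-en-2-yl)hex-5-en-1-yl]-4,6-bis[(triisopropylsilyl)oxy]phenyl}-3-{4-[(triisopropylsilyl)oxy]phenyl}prop-2-yn-1-one
Product: 25 8-[(2R)-5-methyl-2-(prop-1-en-2-yl)hex-5-en-1-yl]-5,7-bis[(triisopropylsilyl)oxy]-2-{4-[(triisopropylsilyl)oxy]phenyl}-4H-chromen-4-one, via enaminone 24 (not isolated)
Conditions: Et2NH (5 equiv), MeCN, rt → 60 °C
Reagents that add atoms: none
Why: Conjugate addition of the secondary amine to the ynone gives β-aminoenone 24, and the C8a hydroxyl then closes ring C by 6-endo-trig addition–elimination with loss of the amine, which shuts out the 5-exo (aurone) mode; O5 is silylated, so only O8a can close, and the aprotic solvent spares the silyl ethers.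

Step 13
Reactants: 25 8-[(2R)-5-methyl-2-(prop-1-en-2-yl)hex-5-en-1-yl]-5,7-bis[(triisopropylsilyl)oxy]-2-{4-[(triisopropylsilyl)oxy]phenyl}-4H-chromen-4-one
Product: 26 5,7-dihydroxy-2-(4-hydroxyphenyl)-8-[(2R)-5-methyl-2-(prop-1-en-2-yl)hex-5-en-1-yl]-4H-chromen-4-one
Conditions: Bu4NF (4 equiv), AcOH (4 equiv), THF, 0 °C → rt
Reagents that add atoms: none
Why: Fluoride-induced cleavage of the three aryl silyl ethers under acetic acid buffering frees the 5-, 7- and 4'-hydroxyls without acid, oxidant or reductant, so the terminal alkenes and C2'' are not at risk.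

Compound list
1 | (+)-limonene 1,2-oxide, (4R)-1-methyl-4-(prop-1-en-2-yl)-7-oxabicyclo[4.1.0]heptane, cis/trans mixture at the epoxide | CC12CC[C@H](CC1O2)C(=C)C | starting material
2 | (4R)-1-methyl-4-(prop-1-en-2-yl)cyclohexane-1,2-diol (limonene-1,2-diol, C1/C2 diastereomers) | CC1(O)CC[C@H](CC1O)C(=C)C | intermediate (not isolated)
3 | (3R)-6-oxo-3-(prop-1-en-2-yl)heptanal | CC(=O)CC[C@H](CC=O)C(=C)C | intermediate
4 | (3R)-6-oxo-3-(prop-1-en-2-yl)heptanoic acid | CC(=O)CC[C@H](CC(=O)O)C(=C)C | intermediate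
5 | methyl (3R)-6-oxo-3-(prop-1-en-2-yl)heptanoate | CC(=O)CC[C@H](CC(=O)OC)C(=C)C | intermediate
6 | methyl (3R)-6-methyl-3-(prop-1-en-2-yl)hept-6-enoate | C=C(C)CC[C@H](CC(=O)OC)C(=C)C | intermediate
7 | lithium (4R)-1,1-dibromo-7-methyl-4-(prop-1-en-2-yl)octa-1,7-dien-2-olate | [Li+].C=C(C)CC[C@H](CC([O-])=C(Br)Br)C(=C)C | intermediate (not isolated)
8 | lithium (4R)-7-methyl-4-(prop-1-en-2-yl)oct-7-en-1-yn-1-olate | [Li+].C=C(C)CC[C@H](CC#C[O-])C(=C)C | intermediate (not isolated)
9 | triisopropyl{[(4R)-7-methyl-4-(prop-1-en-2-yl)oct-7-en-1-yn-1-yl]oxy}silane | C=C(C)CC[C@H](CC#CO[Si](C(C)C)(C(C)C)C(C)C)C(=C)C | intermediate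
10 | cyclobutane-1,3-dione | O=C1CC(=O)C1 | starting material
11 | 3-[(triisopropylsilyl)oxy]cyclobut-2-en-1-one | CC(C)[Si](OC1=CC(=O)C1)(C(C)C)C(C)C | intermediate
12 | 3-[(triisopropylsilyl)oxy]buta-1,3-dien-1-one (vinylketene) | C=C(O[Si](C(C)C)(C(C)C)C(C)C)C=C=O | intermediate (not isolated)
13 | 2-[(2R)-5-methyl-2-(prop-1-en-2-yl)hex-5-en-1-yl]-3-[(triisopropylsilyl)oxy]-4-{1-[(triisopropylsilyl)oxy]ethenyl}cyclobut-2-en-1-one (both C4 epimers) | C=C(C)CC[C@H](CC1=C(O[Si](C(C)C)(C(C)C)C(C)C)C(C(=C)O[Si](C(C)C)(C(C)C)C(C)C)C1=O)C(=C)C | intermediate (not isolated)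
14 | (3E)-2-[(2R)-5-methyl-2-(prop-1-en-2-yl)hex-5-en-1-yl]-3,5-bis[(triisopropylsilyl)oxy]hexa-1,3,5-trien-1-one (dienylketene) | C=C(C)CC[C@H](CC(=C=O)/C(O[Si](C(C)C)(C(C)C)C(C)C)=C\C(=C)O[Si](C(C)C)(C(C)C)C(C)C)C(=C)C | intermediate (not isolated)
15 | 2-[(2R)-5-methyl-2-(prop-1-en-2-yl)hex-5-en-1-yl]-3,5-bis[(triisopropylsilyl)oxy]cyclohexa-2,4-dien-1-one | C=C(C)CC[C@H](CC1=C(O[Si](C(C)C)(C(C)C)C(C)C)C=C(O[Si](C(C)C)(C(C)C)C(C)C)CC1=O)C(=C)C | intermediate (not isolated)
16 | 2-[(2R)-5-methyl-2-(prop-1-en-2-yl)hex-5-en-1-yl]-3,5-bis[(triisopropylsilyl)oxy]phenol | C=C(C)CC[C@H](Cc1c(O)cc(O[Si](C(C)C)(C(C)C)C(C)C)cc1O[Si](C(C)C)(C(C)C)C(C)C)C(=C)C | intermediate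
17 | 2-(hydroxymethyl)-6-[(2R)-5-methyl-2-(prop-1-en-2-yl)hex-5-en-1-yl]-3,5-bis[(triisopropylsilyl)oxy]phenol (salicyl alcohol, magnesium salt in the flask) | C=C(C)CC[C@H](Cc1c(O)c(CO)c(O[Si](C(C)C)(C(C)C)C(C)C)cc1O[Si](C(C)C)(C(C)C)C(C)C)C(=C)C | intermediate (not isolated)
18 | 2-hydroxy-3-[(2R)-5-methyl-2-(prop-1-en-2-yl)hex-5-en-1-yl]-4,6-bis[(triisopropylsilyl)oxy]benzaldehyde | C=C(C)CC[C@H](Cc1c(O)c(C=O)c(O[Si](C(C)C)(C(C)C)C(C)C)cc1O[Si](C(C)C)(C(C)C)C(C)C)C(=C)C | intermediate
19 | 4-ethynylphenol | C#Cc1ccc(O)cc1 | starting material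
20 | (4-ethynylphenoxy)triisopropylsilane | C#Cc1ccc(O[Si](C(C)C)(C(C)C)C(C)C)cc1 | intermediate
21 | lithium {4-[(triisopropylsilyl)oxy]phenyl}acetylide | [Li+].[C-]#Cc1ccc(O[Si](C(C)C)(C(C)C)C(C)C)cc1 | intermediate (not isolated)
22 | 2-(1-hydroxy-3-{4-[(triisopropylsilyl)oxy]phenyl}prop-2-yn-1-yl)-6-[(2R)-5-methyl-2-(prop-1-en-2-yl)hex-5-en-1-yl]-3,5-bis[(triisopropylsilyl)oxy]phenol (both carbinol epimers) | C=C(C)CC[C@H](Cc1c(O)c(C(O)C#Cc2ccc(O[Si](C(C)C)(C(C)C)C(C)C)cc2)c(O[Si](C(C)C)(C(C)C)C(C)C)cc1O[Si](C(C)C)(C(C)C)C(C)C)C(=C)C | intermediate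
23 | 1-{2-hydroxy-3-[(2R)-5-methyl-2-(prop-1-en-2-yl)hex-5-en-1-yl]-4,6-bis[(triisopropylsilyl)oxy]phenyl}-3-{4-[(triisopropylsilyl)oxy]phenyl}prop-2-yn-1-one | C=C(C)CC[C@H](Cc1c(O)c(C(=O)C#Cc2ccc(O[Si](C(C)C)(C(C)C)C(C)C)cc2)c(O[Si](C(C)C)(C(C)C)C(C)C)cc1O[Si](C(C)C)(C(C)C)C(C)C)C(=C)C | intermediate
24 | 3-(diethylamino)-1-{2-hydroxy-3-[(2R)-5-methyl-2-(prop-1-en-2-yl)hex-5-en-1-yl]-4,6-bis[(triisopropylsilyl)oxy]phenyl}-3-{4-[(triisopropylsilyl)oxy]phenyl}prop-2-en-1-one | C=C(C)CC[C@H](Cc1c(O)c(C(=O)C=C(N(CC)CC)c2ccc(O[Si](C(C)C)(C(C)C)C(C)C)cc2)c(O[Si](C(C)C)(C(C)C)C(C)C)cc1O[Si](C(C)C)(C(C)C)C(C)C)C(=C)C | intermediate (not isolated)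
25 | 8-[(2R)-5-methyl-2-(prop-1-en-2-yl)hex-5-en-1-yl]-5,7-bis[(triisopropylsilyl)oxy]-2-{4-[(triisopropylsilyl)oxy]phenyl}-4H-chromen-4-one | C=C(C)CC[C@H](Cc1c(O[Si](C(C)C)(C(C)C)C(C)C)cc(O[Si](C(C)C)(C(C)C)C(C)C)c2c(=O)cc(-c3ccc(O[Si](C(C)C)(C(C)C)C(C)C)cc3)oc12)C(=C)C | intermediate
26 | 5,7-dihydroxy-2-(4-hydroxyphenyl)-8-[(2R)-5-methyl-2-(prop-1-en-2-yl)hex-5-en-1-yl]-4H-chromen-4-one | C=C(C)CC[C@H](Cc1c(O)cc(O)c2c(=O)cc(-c3ccc(O)cc3)oc12)C(=C)C | target

Total step count: 13.
Longest linear sequence: 11 steps (steps 1–5, 7, 8, 10–13, from 1 to 26); steps 6 and 9 are one-step side branches.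

Steps most likely to fail

Step 7. The donor-substituted cyclobutenone may open too slowly at temperatures that the ynol ether tolerates, so that the alkyne is lost to dimerisation or desilylation, or the phenol formed may be acylated by remaining vinylketene. The fallback makes the same vinylketene at room temperature by photochemical Wolff rearrangement. It sets out from 9 and from commercial butane-2,3-dione (CC(=O)C(C)=O). The dione is monosilylated (i-Pr3SiOTf, Et3N, CH2Cl2) to 3-[(triisopropylsilyl)oxy]but-3-en-2-one F1. The lithium enolate of F1 (LiN(SiMe3)2, THF, −78 °C) is acylated with 2,2,2-trifluoroethyl trifluoroacetate to 1,1,1-trifluoro-5-[(triisopropylsilyl)oxy]hex-5-ene-2,4-dione F2. Detrifluoroacetylative diazo transfer (MsN3, Et3N, H2O, MeCN) then gives 1-diazo-3-[(triisopropylsilyl)oxy]but-3-en-2-one F3. Irradiation of F3 with 9 (low-pressure mercury lamp, CH2Cl2, rt, then 80 °C) should give vinylketene 12, which follows the same cascade and comes back to the route at phenol 16.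

Step 5. The ester may be enolised in competition with LiCHBr2 addition, the carbenoid rearrangement may stop short, or the ynolate may be silylated on carbon to a silylketene. The fallback reaches the ynolate by oxidising an acetylide. It sets out from ester 6, which is reduced (i-Bu2AlH, CH2Cl2, −78 °C) to (3R)-6-methyl-3-(prop-1-en-2-yl)hept-6-enal F4. Ohira–Bestmann alkynylation (dimethyl (1-diazo-2-oxopropyl)phosphonate, K2CO3, MeOH) gives (4R)-7-methyl-4-(prop-1-en-2-yl)oct-7-en-1-yne F5. Deprotonation (LiN(SiMe3)2, THF, −78 °C) and oxidation of the lithium acetylide with t-BuOOLi (−78 → 0 °C) should give ynolate 8, which is silylated with i-Pr3SiOTf and comes back to the route at 9.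

Step 8. Formylation at the crowded carbon between the hydroxyl and the O5 silyl ether may be slow; at reflux the silyl group may move from O5 to the intermediate benzylic alkoxide, or a diarylmethane may form. The fallback separates hydroxymethylation from oxidation with a boron template. It sets out from phenol 16: PhB(OH)2, (CH2O)n and catalytic EtCO2H in refluxing PhH with water removal should give 8-[(2R)-5-methyl-2-(prop-1-en-2-yl)hex-5-en-1-yl]-2-phenyl-5,7-bis[(triisopropylsilyl)oxy]-4H-1,3,2-benzodioxaborinine F6. Oxidative cleavage of the boron template (H2O2, THF, 0 °C) releases salicyl alcohol 17, which is isolated and oxidised with MnO2 (CH2Cl2, rt), so the sequence comes back to the route at aldehyde 18.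

Further compounds
F1 | step 7 | 3-[(triisopropylsilyl)oxy]but-3-en-2-one | CC(=O)C(=C)O[Si](C(C)C)(C(C)C)C(C)C
F2 | step 7 | 1,1,1-trifluoro-5-[(triisopropylsilyl)oxy]hex-5-ene-2,4-dione | C=C(O[Si](C(C)C)(C(C)C)C(C)C)C(=O)CC(=O)C(F)(F)F
F3 | step 7 | 1-diazo-3-[(triisopropylsilyl)oxy]but-3-en-2-one | C=C(O[Si](C(C)C)(C(C)C)C(C)C)C(=O)C=[N+]=[N-]
F4 | step 5 | (3R)-6-methyl-3-(prop-1-en-2-yl)hept-6-enal | C=C(C)CC[C@H](CC=O)C(=C)C
F5 | step 5 | (4R)-7-methyl-4-(prop-1-en-2-yl)oct-7-en-1-yne | C=C(C)CC[C@H](CC#C)C(=C)C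
F6 | step 8 | 8-[(2R)-5-methyl-2-(prop-1-en-2-yl)hex-5-en-1-yl]-2-phenyl-5,7-bis[(triisopropylsilyl)oxy]-4H-1,3,2-benzodioxaborinine | C=C(C)CC[C@H](Cc1c2OB(c3ccccc3)OCc2c(O[Si](C(C)C)(C(C)C)C(C)C)cc1O[Si](C(C)C)(C(C)C)C(C)C)C(=C)C
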